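**Strategy.** The only stereocentre, C2 of the pyran ring, carries a methyl group and a CH2-linked chain. Both are traced back to CH2OH arms, so C2 is built achiral in a 2,2-bis(hydroxymethyl)chroman-4-one whose benzene ring already holds the C5 and C8 oxygens as MOM ethers. A lipase then acetylates one enantiotopic arm with vinyl acetate, which fixes C2 without forming a skeletal bond. The free arm is oxidised and extended by Wittig olefination and hydrogenation, the ester arm is reduced to methyl, the C4 ketone becomes the C3=C4 alkene, and C6 (para to O1) is acetylated for a Claisen–Schmidt condensation before global deprotection.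

Key step: step 8

Assumption 1: the lipase, picked by screening, is taken to deliver the (R)-monoacetate 15; this enantiomer is wanted because its free arm can be oxidised at once and its ester arm becomes methyl only after deacetylation, so neither acyl migration nor acetoxonium scrambling can erode C2 (with the mirror-image monoacetate the two arms would simply exchange roles).
Assumption 2: 6, 14, 33 and all reagents are commercial; 10 is supplied as its dimer.

**Step 1**
Reactants: 1 2,5-dihydroxybenzaldehyde
Product: 2 2,5-bis(methoxymethoxy)benzaldehyde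
Conditions: MOMCl, NaH, DMF, 0 °C → rt
Reagents that add atoms: chloromethyl methyl ether, COCCl
Why: Williamson-type O-alkylation of both phenoxides (acetal protection); NaH also deprotonates the 2-OH that is hydrogen-bonded to the aldehyde.

**Step 2**
Reactants: 2 2,5-bis(methoxymethoxy)benzaldehyde
Product: 4 2,5-bis(methoxymethoxy)phenol, via aryl formate 3 (not isolated)
Conditions: mCPBA, CH2Cl2, 0 °C → rt; then K2CO3 (cat.), MeOH, rt
Reagents that add atoms: 3-chloroperbenzoic acid, O=C(OO)c1cccc(Cl)c1
Why: Baeyer–Villiger oxidation of an electron-rich benzaldehyde proceeds with aryl migration to the formate, which is cleaved by transesterification; the new phenol oxygen is the later O1.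

**Step 3**
Reactants: 4 2,5-bis(methoxymethoxy)phenol
Product: 5 2-(1-ethoxyethoxy)-1,4-bis(methoxymethoxy)benzene
Conditions: ethyl vinyl ether, PPTS (cat.), CH2Cl2, rt
Reagents that add atoms: ethyl vinyl ether, C=COCC
Why: acid-catalysed addition of the phenol to the enol ether (acetal protection) gives a directing group far more acid-labile than MOM; the new acetal centre is racemic and is lost in step 4.

**Step 4**
Reactants: 5 2-(1-ethoxyethoxy)-1,4-bis(methoxymethoxy)benzene; 6 N-methoxy-N-methylacetamide
Product: 9 1-[2-hydroxy-3,6-bis(methoxymethoxy)phenyl]ethan-1-one, via aryllithium 7 (not isolated), via ethoxyethyl-protected ketone 8 (not isolated)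
Conditions: n-BuLi, THF, 0 °C; 6, −78 → 0 °C; then AcOH–H2O, rt
Reagents that add atoms: none
Why: directed ortho-metalation occurs at the one position flanked by two acetal oxygens, the Weinreb amide stops at the ketone through its chelated adduct, and dilute AcOH hydrolyses the acetaldehyde-derived acetal while the formaldehyde-derived MOM ethers stay.

**Step 5**
Reactants: 10 1,3-dihydroxyacetone
Product: 11 1,3-bis[(tert-butyldimethylsilyl)oxy]propan-2-one
Conditions: TBSCl, imidazole, DMF, rt
Reagents that add atoms: tert-butyl(chloro)dimethylsilane, CC(C)(C)[Si](C)(C)Cl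
Why: standard silylation of the two primary hydroxyl groups; the dimer dissociates to the monomer under these conditions.

**Step 6**
Reactants: 9 1-[2-hydroxy-3,6-bis(methoxymethoxy)phenyl]ethan-1-one; 11 1,3-bis[(tert-butyldimethylsilyl)oxy]propan-2-one
Product: 12 2,2-bis{[(tert-butyldimethylsilyl)oxy]methyl}-5,8-bis(methoxymethoxy)chroman-4-one
Conditions: pyrrolidine, toluene, 4 Å MS, 80 °C
Reagents that add atoms: none
Why: Kabbe condensation, in which amine-mediated aldol-type condensation of the acetyl group with the activated alpha,alpha'-dioxygenated ketone gives an enone that the phenol closes by 6-membered oxa-Michael addition; C2 is achiral because both arms are identical.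

**Step 7**
Reactants: 12 2,2-bis{[(tert-butyldimethylsilyl)oxy]methyl}-5,8-bis(methoxymethoxy)chroman-4-one
Product: 13 2,2-bis(hydroxymethyl)-5,8-bis(methoxymethoxy)chroman-4-one
Conditions: Bu4NF, AcOH, THF, 0 °C → rt
Reagents that add atoms: none
Why: fluoride-induced desilylation is orthogonal to the MOM ethers, and the AcOH buffer prevents base-induced retro-oxa-Michael opening of the pyranone.

**Step 8 (key step)**
Reactants: 13 2,2-bis(hydroxymethyl)-5,8-bis(methoxymethoxy)chroman-4-one; 14 vinyl acetate
Product: 15 [(2R)-2-(hydroxymethyl)-5,8-bis(methoxymethoxy)-4-oxochroman-2-yl]methyl acetate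
Conditions: immobilised lipase (Burkholderia cepacia or Candida antarctica B, by screening), vinyl acetate, t-BuOMe, 30 °C
Reagents that add atoms: none
Why: The catalytic serine of the lipase is acetylated by vinyl acetate and hands the acetyl group to the one hydroxymethyl arm of 13 that fits the acceptor pocket, while the released vinyl alcohol tautomerises to acetaldehyde and makes the transfer irreversible. The closest known reaction type is the lipase-catalysed desymmetrisation of prochiral 2,2-disubstituted propane-1,3-diols by irreversible acyl transfer. No ring is closed and no skeletal bond is formed; the only change is that C2 becomes a stereocentre. Its configuration is set by the enzyme alone (catalyst control), which has to tell the flat aryl ether oxygen O1 from the C3 methylene next to the C4 ketone. The step needs enantiotopic-group selectivity and a stop at the monoester: both arms are unhindered primary alcohols, the two other substituents on C2 differ clearly in shape and polarity, and any slow second acetylation should remove mainly the minor monoacetate enantiomer as achiral diacetate. The neutral medium leaves the MOM ethers and the base-sensitive beta-aryloxy ketone untouched.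

**Step 9**
Reactants: 15 [(2R)-2-(hydroxymethyl)-5,8-bis(methoxymethoxy)-4-oxochroman-2-yl]methyl acetate
Product: 16 [(2S)-2-formyl-5,8-bis(methoxymethoxy)-4-oxochroman-2-yl]methyl acetate
Conditions: Dess–Martin periodinane, CH2Cl2, rt
Reagents that add atoms: none
Why: Dess–Martin oxidation consumes the free arm at once under non-basic conditions, so the acetyl group cannot migrate between the arms; the aldehyde has no alpha-hydrogen and C2 is untouched (the descriptor changes only through the priority rules).

**Step 10**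
Reactants: 17 4-bromo-2-methylbutan-2-ol
Product: 18 [(4-bromo-2-methylbutan-2-yl)oxy]triethylsilane
Conditions: Et3SiOTf, 2,6-lutidine, CH2Cl2, 0 °C
Reagents that add atoms: triethylsilyl trifluoromethanesulfonate, CC[Si](CC)(CC)OS(=O)(=O)C(F)(F)F
Why: silylation of the tertiary alcohol with the silyl triflate, so that no alkoxide or free hydroxyl group interferes in steps 12, 15, 19 and 20.

**Step 11**
Reactants: 18 [(4-bromo-2-methylbutan-2-yl)oxy]triethylsilane
Product: 19 triphenyl{3-methyl-3-[(triethylsilyl)oxy]butyl}phosphonium bromide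
Conditions: PPh3, MeCN, reflux
Reagents that add atoms: triphenylphosphine, c1ccc(cc1)P(c1ccccc1)c1ccccc1
Why: SN2 quaternisation of the phosphine by the unhindered primary bromide under neutral conditions that the silyl ether tolerates.

**Step 12**
Reactants: 16 [(2S)-2-formyl-5,8-bis(methoxymethoxy)-4-oxochroman-2-yl]methyl acetate; 19 triphenyl{3-methyl-3-[(triethylsilyl)oxy]butyl}phosphonium bromide
Product: 21 [(2R)-5,8-bis(methoxymethoxy)-2-{(1Z)-4-methyl-4-[(triethylsilyl)oxy]pent-1-en-1-yl}-4-oxochroman-2-yl]methyl acetate, via phosphorus ylide 20 (not isolated)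
Conditions: 19, NaN(SiMe3)2 (slight deficit), THF, 0 °C; then 16, −78 → 0 °C
Reagents that add atoms: none
Why: Wittig olefination with a non-stabilised ylide, which should take the non-enolisable aldehyde at −78 °C far faster than the hindered, electron-rich aryl ketone or the acetate, while the deficit of base avoids enolisation at C3; the alkene geometry (mainly Z) is irrelevant.

**Step 13**
Reactants: 21 [(2R)-5,8-bis(methoxymethoxy)-2-{(1Z)-4-methyl-4-[(triethylsilyl)oxy]pent-1-en-1-yl}-4-oxochroman-2-yl]methyl acetate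
Product: 22 [(2S)-5,8-bis(methoxymethoxy)-2-{4-methyl-4-[(triethylsilyl)oxy]pentyl}-4-oxochroman-2-yl]methyl acetate
Conditions: H2 (1 atm), Pd/C, EtOAc, rt
Reagents that add atoms: none
Why: heterogeneous catalytic hydrogenation of the disubstituted alkene in neutral EtOAc spares the aryl ketone, MOM and silyl ethers, and it is done while C4 is still a ketone so that no C3=C4 alkene is present.

**Step 14**
Reactants: 22 [(2S)-5,8-bis(methoxymethoxy)-2-{4-methyl-4-[(triethylsilyl)oxy]pentyl}-4-oxochroman-2-yl]methyl acetate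
Product: 23 (2S)-2-(hydroxymethyl)-5,8-bis(methoxymethoxy)-2-{4-methyl-4-[(triethylsilyl)oxy]pentyl}chroman-4-one
Conditions: K2CO3 (cat.), MeOH, 0 °C
Reagents that add atoms: none
Why: base-catalysed methanolysis of the primary acetate, kept cold and brief so that the beta-aryloxy ketone does not open by retro-oxa-Michael reaction and C2 keeps its configuration.

**Step 15**
Reactants: 23 (2S)-2-(hydroxymethyl)-5,8-bis(methoxymethoxy)-2-{4-methyl-4-[(triethylsilyl)oxy]pentyl}chroman-4-one
Product: 25 (2S)-2-(iodomethyl)-5,8-bis(methoxymethoxy)-2-{4-methyl-4-[(triethylsilyl)oxy]pentyl}chroman-4-one, via neopentyl triflate 24 (not isolated)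
Conditions: Tf2O, 2,6-lutidine, CH2Cl2, −40 °C; then Bu4NI, −40 °C → rt
Reagents that add atoms: tetrabutylammonium iodide, CCCC[N+](CCCC)(CCCC)CCCC.[I-]
Why: sulfonylation followed by Finkelstein-type SN2 displacement, the triflate being reactive enough for the neopentyl-type carbon; the weak hindered base does not enolise the ketone, and no ester neighbour remains that could scramble the arms.

**Step 16**
Reactants: 25 (2S)-2-(iodomethyl)-5,8-bis(methoxymethoxy)-2-{4-methyl-4-[(triethylsilyl)oxy]pentyl}chroman-4-one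
Product: 26 (2S)-5,8-bis(methoxymethoxy)-2-methyl-2-{4-methyl-4-[(triethylsilyl)oxy]pentyl}chroman-4-one
Conditions: Bu3SnH (excess, concentrated), AIBN (cat.), toluene, 80 °C
Reagents that add atoms: none
Why: radical-chain dehalogenation, run before the C3=C4 alkene exists so that the primary radical has nothing to add to, and at high tin hydride concentration so that it is trapped before any fragmentation.

**Step 17**
Reactants: 26 (2S)-5,8-bis(methoxymethoxy)-2-methyl-2-{4-methyl-4-[(triethylsilyl)oxy]pentyl}chroman-4-one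
Product: 27 (2S)-6-bromo-5,8-bis(methoxymethoxy)-2-methyl-2-{4-methyl-4-[(triethylsilyl)oxy]pentyl}chroman-4-one
Conditions: NBS, MeCN, 0 °C → rt
Reagents that add atoms: N-bromosuccinimide, O=C1CCC(=O)N1Br
Why: electrophilic aromatic bromination should go to C6, which is para to O1, ortho to the C5 ether and meta to the carbonyl-bearing C4a, whereas C7 is para to C4a and activated by one oxygen only.

**Step 18**
Reactants: 27 (2S)-6-bromo-5,8-bis(methoxymethoxy)-2-methyl-2-{4-methyl-4-[(triethylsilyl)oxy]pentyl}chroman-4-one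
Product: 28 (2S,4RS)-6-bromo-5,8-bis(methoxymethoxy)-2-methyl-2-{4-methyl-4-[(triethylsilyl)oxy]pentyl}chroman-4-ol
Conditions: NaBH4, MeOH–THF, 0 °C → rt
Reagents that add atoms: none
Why: hydride reduction of the aryl ketone; the new C4 carbinol centre forms as a mixture of epimers, which is of no consequence because C4 becomes sp2 in step 19.

**Step 19**
Reactants: 28 (2S,4RS)-6-bromo-5,8-bis(methoxymethoxy)-2-methyl-2-{4-methyl-4-[(triethylsilyl)oxy]pentyl}chroman-4-ol
Product: 30 {[5-((2S)-6-bromo-5,8-bis(methoxymethoxy)-2-methyl-2H-chromen-2-yl)-2-methylpentan-2-yl]oxy}triethylsilane, via benzylic mesylate 29 (not isolated)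
Conditions: MsCl, Et3N, CH2Cl2, 0 °C → rt
Reagents that add atoms: none
Why: sulfonylation and elimination of a benzylic mesylate that ionises readily next to the ortho oxygens; only C3 carries beta-hydrogens, so the C3=C4 alkene is the sole product, and the acid-free conditions spare the MOM and silyl ethers.

**Step 20**
Reactants: 30 {[5-((2S)-6-bromo-5,8-bis(methoxymethoxy)-2-methyl-2H-chromen-2-yl)-2-methylpentan-2-yl]oxy}triethylsilane; 6 N-methoxy-N-methylacetamide
Product: 32 1-[(2S)-5,8-bis(methoxymethoxy)-2-methyl-2-{4-methyl-4-[(triethylsilyl)oxy]pentyl}-2H-chromen-6-yl]ethan-1-one, via aryllithium 31 (not isolated)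
Conditions: n-BuLi, THF, −78 °C; then 6, −78 → 0 °C
Reagents that add atoms: none
Why: bromine–lithium exchange gives the C6 aryllithium, stabilised by the neighbouring MOM oxygen, and Weinreb ketone synthesis stops at the methyl ketone.

**Step 21**
Reactants: 32 1-[(2S)-5,8-bis(methoxymethoxy)-2-methyl-2-{4-methyl-4-[(triethylsilyl)oxy]pentyl}-2H-chromen-6-yl]ethan-1-one; 33 4-(methoxymethoxy)benzaldehyde
Product: 34 (2E)-1-[(2S)-5,8-bis(methoxymethoxy)-2-methyl-2-{4-methyl-4-[(triethylsilyl)oxy]pentyl}-2H-chromen-6-yl]-3-[4-(methoxymethoxy)phenyl]prop-2-en-1-one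
Conditions: KOH, EtOH, rt
Reagents that add atoms: none
Why: Claisen–Schmidt aldol condensation of the methyl ketone with a non-enolisable aldehyde; E1cB dehydration gives the conjugated E-enone, and with all phenols masked no flavanone can form.

**Step 22**
Reactants: 34 (2E)-1-[(2S)-5,8-bis(methoxymethoxy)-2-methyl-2-{4-methyl-4-[(triethylsilyl)oxy]pentyl}-2H-chromen-6-yl]-3-[4-(methoxymethoxy)phenyl]prop-2-en-1-one
Product: 35 (2E)-1-[(2S)-5,8-dihydroxy-2-(4-hydroxy-4-methylpentyl)-2-methyl-2H-chromen-6-yl]-3-(4-hydroxyphenyl)prop-2-en-1-one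
Conditions: HCl (1.25 M in MeOH), rt, argon
Reagents that add atoms: none
Why: acid-catalysed acetal exchange removes the three MOM ethers and methanolysis removes the silyl ether in one operation; room temperature and exclusion of air are chosen to avoid flavanone closure, attack on the tertiary alcohol and oxidation of the hydroquinone.

**Compound list**
1 | 2,5-dihydroxybenzaldehyde | O=Cc1cc(O)ccc1O | starting material
2 | 2,5-bis(methoxymethoxy)benzaldehyde | O=Cc1cc(OCOC)ccc1OCOC | intermediate
3 | 2,5-bis(methoxymethoxy)phenyl formate | O=COc1cc(OCOC)ccc1OCOC | intermediate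
4 | 2,5-bis(methoxymethoxy)phenol | Oc1cc(OCOC)ccc1OCOC | intermediate
5 | 2-(1-ethoxyethoxy)-1,4-bis(methoxymethoxy)benzene (racemic acetal) | CCOC(C)Oc1cc(OCOC)ccc1OCOC | intermediate
6 | N-methoxy-N-methylacetamide | CC(=O)N(C)OC | starting material
7 | [2-(1-ethoxyethoxy)-3,6-bis(methoxymethoxy)phenyl]lithium | CCOC(C)Oc1c([Li])c(OCOC)ccc1OCOC | intermediate
8 | 1-[2-(1-ethoxyethoxy)-3,6-bis(methoxymethoxy)phenyl]ethan-1-one | CCOC(C)Oc1c(C(C)=O)c(OCOC)ccc1OCOC | intermediate
9 | 1-[2-hydroxy-3,6-bis(methoxymethoxy)phenyl]ethan-1-one | CC(=O)c1c(O)c(OCOC)ccc1OCOC | intermediate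
10 | 1,3-dihydroxyacetone (supplied as its dimer) | O=C(CO)CO | starting material
11 | 1,3-bis[(tert-butyldimethylsilyl)oxy]propan-2-one | CC(C)(C)[Si](C)(C)OCC(=O)CO[Si](C)(C)C(C)(C)C | intermediate
12 | 2,2-bis{[(tert-butyldimethylsilyl)oxy]methyl}-5,8-bis(methoxymethoxy)chroman-4-one | O=C1CC(CO[Si](C)(C)C(C)(C)C)(CO[Si](C)(C)C(C)(C)C)Oc2c(OCOC)ccc(OCOC)c12 | intermediate
13 | 2,2-bis(hydroxymethyl)-5,8-bis(methoxymethoxy)chroman-4-one | O=C1CC(CO)(CO)Oc2c(OCOC)ccc(OCOC)c12 | intermediate
14 | vinyl acetate | C=COC(C)=O | starting material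
15 | [(2R)-2-(hydroxymethyl)-5,8-bis(methoxymethoxy)-4-oxochroman-2-yl]methyl acetate | CC(=O)OC[C@]1(CO)CC(=O)c2c(OCOC)ccc(OCOC)c2O1 | intermediate
16 | [(2S)-2-formyl-5,8-bis(methoxymethoxy)-4-oxochroman-2-yl]methyl acetate | O=C[C@@]1(COC(C)=O)CC(=O)c2c(OCOC)ccc(OCOC)c2O1 | intermediate
17 | 4-bromo-2-methylbutan-2-ol | CC(C)(O)CCBr | starting material
18 | [(4-bromo-2-methylbutan-2-yl)oxy]triethylsilane | CC[Si](CC)(CC)OC(C)(C)CCBr | intermediate
19 | triphenyl{3-methyl-3-[(triethylsilyl)oxy]butyl}phosphonium bromide | CC[Si](CC)(CC)OC(C)(C)CC[P+](c1ccccc1)(c1ccccc1)c1ccccc1.[Br-] | intermediate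
20 | triphenyl{3-methyl-3-[(triethylsilyl)oxy]butylidene}phosphorane | CC[Si](CC)(CC)OC(C)(C)CC=P(c1ccccc1)(c1ccccc1)c1ccccc1 | intermediate
21 | [(2R)-5,8-bis(methoxymethoxy)-2-{(1Z)-4-methyl-4-[(triethylsilyl)oxy]pent-1-en-1-yl}-4-oxochroman-2-yl]methyl acetate | CC[Si](CC)(CC)OC(C)(C)C/C=C\[C@@]1(COC(C)=O)CC(=O)c2c(OCOC)ccc(OCOC)c2O1 | intermediate
22 | [(2S)-5,8-bis(methoxymethoxy)-2-{4-methyl-4-[(triethylsilyl)oxy]pentyl}-4-oxochroman-2-yl]methyl acetate | CC[Si](CC)(CC)OC(C)(C)CCC[C@@]1(COC(C)=O)CC(=O)c2c(OCOC)ccc(OCOC)c2O1 | intermediate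
23 | (2S)-2-(hydroxymethyl)-5,8-bis(methoxymethoxy)-2-{4-methyl-4-[(triethylsilyl)oxy]pentyl}chroman-4-one | CC[Si](CC)(CC)OC(C)(C)CCC[C@@]1(CO)CC(=O)c2c(OCOC)ccc(OCOC)c2O1 | intermediate
24 | [(2S)-5,8-bis(methoxymethoxy)-2-{4-methyl-4-[(triethylsilyl)oxy]pentyl}-4-oxochroman-2-yl]methyl trifluoromethanesulfonate | CC[Si](CC)(CC)OC(C)(C)CCC[C@@]1(COS(=O)(=O)C(F)(F)F)CC(=O)c2c(OCOC)ccc(OCOC)c2O1 | intermediate
25 | (2S)-2-(iodomethyl)-5,8-bis(methoxymethoxy)-2-{4-methyl-4-[(triethylsilyl)oxy]pentyl}chroman-4-one | CC[Si](CC)(CC)OC(C)(C)CCC[C@@]1(CI)CC(=O)c2c(OCOC)ccc(OCOC)c2O1 | intermediate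
26 | (2S)-5,8-bis(methoxymethoxy)-2-methyl-2-{4-methyl-4-[(triethylsilyl)oxy]pentyl}chroman-4-one | CC[Si](CC)(CC)OC(C)(C)CCC[C@@]1(C)CC(=O)c2c(OCOC)ccc(OCOC)c2O1 | intermediate
27 | (2S)-6-bromo-5,8-bis(methoxymethoxy)-2-methyl-2-{4-methyl-4-[(triethylsilyl)oxy]pentyl}chroman-4-one | CC[Si](CC)(CC)OC(C)(C)CCC[C@@]1(C)CC(=O)c2c(OCOC)c(Br)cc(OCOC)c2O1 | intermediate
28 | (2S,4RS)-6-bromo-5,8-bis(methoxymethoxy)-2-methyl-2-{4-methyl-4-[(triethylsilyl)oxy]pentyl}chroman-4-ol (C4 epimers) | CC[Si](CC)(CC)OC(C)(C)CCC[C@@]1(C)CC(O)c2c(OCOC)c(Br)cc(OCOC)c2O1 | intermediate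
29 | (2S,4RS)-6-bromo-5,8-bis(methoxymethoxy)-2-methyl-2-{4-methyl-4-[(triethylsilyl)oxy]pentyl}chroman-4-yl methanesulfonate | CC[Si](CC)(CC)OC(C)(C)CCC[C@@]1(C)CC(OS(C)(=O)=O)c2c(OCOC)c(Br)cc(OCOC)c2O1 | intermediate
30 | {[5-((2S)-6-bromo-5,8-bis(methoxymethoxy)-2-methyl-2H-chromen-2-yl)-2-methylpentan-2-yl]oxy}triethylsilane | CC[Si](CC)(CC)OC(C)(C)CCC[C@@]1(C)C=Cc2c(OCOC)c(Br)cc(OCOC)c2O1 | intermediate
31 | [(2S)-5,8-bis(methoxymethoxy)-2-methyl-2-{4-methyl-4-[(triethylsilyl)oxy]pentyl}-2H-chromen-6-yl]lithium | CC[Si](CC)(CC)OC(C)(C)CCC[C@@]1(C)C=Cc2c(OCOC)c([Li])cc(OCOC)c2O1 | intermediate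
32 | 1-[(2S)-5,8-bis(methoxymethoxy)-2-methyl-2-{4-methyl-4-[(triethylsilyl)oxy]pentyl}-2H-chromen-6-yl]ethan-1-one | CC[Si](CC)(CC)OC(C)(C)CCC[C@@]1(C)C=Cc2c(OCOC)c(C(C)=O)cc(OCOC)c2O1 | intermediate
33 | 4-(methoxymethoxy)benzaldehyde | COCOc1ccc(C=O)cc1 | starting material
34 | (2E)-1-[(2S)-5,8-bis(methoxymethoxy)-2-methyl-2-{4-methyl-4-[(triethylsilyl)oxy]pentyl}-2H-chromen-6-yl]-3-[4-(methoxymethoxy)phenyl]prop-2-en-1-one | CC[Si](CC)(CC)OC(C)(C)CCC[C@@]1(C)C=Cc2c(OCOC)c(C(=O)/C=C/c3ccc(OCOC)cc3)cc(OCOC)c2O1 | intermediate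
35 | (2E)-1-[(2S)-5,8-dihydroxy-2-(4-hydroxy-4-methylpentyl)-2-methyl-2H-chromen-6-yl]-3-(4-hydroxyphenyl)prop-2-en-1-one | CC(C)(O)CCC[C@@]1(C)C=Cc2c(O)c(C(=O)/C=C/c3ccc(O)cc3)cc(O)c2O1 | target

**Step count and risks**
Total step count: 22. Longest linear sequence: 19 steps (steps 1–4, 6–9 and 12–22, from 1 to 35).

Steps most likely to fail:

1. Step 8. The enzyme may discriminate the two enantiotopic arms poorly, acetylate the wrong arm, or run on to the diacetate. The fallback sets out from 13 and returns at 15. Both arms of 13 are acetylated (Ac2O, pyridine, DMAP) to the diacetate F1, and one enantiotopic ester group is then hydrolysed by a lipase or esterase in phosphate buffer at pH 7. Because the enzyme now removes the acetyl group from the arm it would otherwise acylate, this hydrolytic mode should give the opposite monoacetate enantiomer and so also corrects a wrong sense of induction; the product is 15.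

2. Step 12. The basic ylide may enolise the C4 ketone, which opens the pyranone by retro-oxa-Michael reaction and would also erase C2, or it may attack the ketone or the acetate. The fallback sets out from 16 and returns at 22. The aldehyde is methylenated under non-basic, aldehyde-selective conditions (CH2I2, Zn, Ti(OiPr)4, THF) to the vinyl compound F2. Cross-metathesis of F2 with the triethylsilyl ether of 2-methylpent-4-en-2-ol F3 (from the commercial alcohol with Et3SiOTf and 2,6-lutidine), using the second-generation Hoveyda–Grubbs catalyst, gives the (E)-alkene F4, which is hydrogenated as in step 13 to 22.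

3. Step 6. The bulky acyclic ketone 11 may condense too slowly, so that self-condensation and loss of silyl groups take over. The fallback sets out from 9 and returns at 13. Compound 9 is condensed under the same amine catalysis with the cyclic, tied-back ketone 2,2-dimethyl-1,3-dioxan-5-one (commercial) to the spiro acetonide F5, and the ketal is then removed with 80% aqueous AcOH at rt, which the aryl MOM ethers should survive, to give 13.

**Further compounds**
F1 | step 8 | [5,8-bis(methoxymethoxy)-4-oxochromane-2,2-diyl]bis(methylene) diacetate | CC(=O)OCC1(COC(C)=O)CC(=O)c2c(OCOC)ccc(OCOC)c2O1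
F2 | step 12 | [(2R)-2-ethenyl-5,8-bis(methoxymethoxy)-4-oxochroman-2-yl]methyl acetate | C=C[C@@]1(COC(C)=O)CC(=O)c2c(OCOC)ccc(OCOC)c2O1
F3 | step 12 | triethyl[(2-methylpent-4-en-2-yl)oxy]silane | C=CCC(C)(C)O[Si](CC)(CC)CC
F4 | step 12 | [(2R)-5,8-bis(methoxymethoxy)-2-{(1E)-4-methyl-4-[(triethylsilyl)oxy]pent-1-en-1-yl}-4-oxochroman-2-yl]methyl acetate | CC[Si](CC)(CC)OC(C)(C)C/C=C/[C@@]1(COC(C)=O)CC(=O)c2c(OCOC)ccc(OCOC)c2O1
F5 | step 6 | 2',2'-dimethyl-5,8-bis(methoxymethoxy)spiro[chromane-2,5'-[1,3]dioxan]-4-one | CC1(C)OCC2(CO1)CC(=O)c1c(OCOC)ccc(OCOC)c1O2
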